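## Retrosynthetic overview

1. Target ⇒ 7-endo-prenyl type A bicyclo[3.3.1]nonane-2,4,9-trione by one aerobic cascade: the C3 enol carbon, oxidised to an α,α′-diketo radical, bonds to alkene carbon C28 (two normally nucleophilic carbons); then O2 capture, peroxyl 7-exo closure onto the C3 prenyl group, second O2 capture.
2. Prenyl groups on C3 and C5 ⇒ allyl placeholders (cross-metathesis), so no ring-bound prenyl competes during ring-B closure.
3. Ring B ⇒ C1–C8 bond by photochemical proton-transfer cyclisation of a dearomatised acylphloroglucinol onto an isopropenyl group.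
4. C5–C6 ⇒ alkylative dearomatisation of 3,5-diallyl-2,4,6-trihydroxybenzophenone with (R)-lavandulyl triflate; C7 comes from the chiral pool.
5. Ring order: acylphloroglucinol ring (dearomatised) → ring B (bicyclo[3.3.1]) → seven-membered carbocycle (homoadamantane) → 1,2-dioxepane.

Assumptions: (R)-(−)-lavandulol is bought as the single enantiomer. Locants follow the usual PPAP numbering: C1 benzoyl-bearing bridgehead, C2/C4/C9 carbonyls, C3 diketone carbon, C5 second bridgehead, C6–C8 ring B, C17–C21 the C3 prenyl, C27–C31 the C7 prenyl.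

## Route

Step 1
Reactants: 1 2,4,6-trihydroxybenzophenone; 2 allyl bromide
Product: 3 3,5-diallyl-2,4,6-trihydroxybenzophenone
Conditions: 2 (2.1 equiv), 10% aq. KOH, 0 °C → rt
Reagents that add atoms: none
Why: Aqueous-base C-allylation of an acylphloroglucinol, in which the phloroglucinolate reacts at its two free ring carbons and water suppresses O-alkylation; no stereocentre is formed.

Step 2
Reactants: 4 (R)-(−)-lavandulol
Product: 5 (R)-lavandulyl triflate [(2R)-5-methyl-2-(prop-1-en-2-yl)hex-4-en-1-yl trifluoromethanesulfonate]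
Conditions: Tf2O, 2,6-lutidine, CH2Cl2, −78 °C; cold work-up, used at once
Reagents that add atoms: triflic anhydride, O=S(=O)(OS(=O)(=O)C(F)(F)F)C(F)(F)F
Why: Standard O-sulfonylation of a primary alcohol at low temperature, which leaves the adjacent stereocentre and both alkenes untouched.

Step 3
Reactants: 3 3,5-diallyl-2,4,6-trihydroxybenzophenone; 5 (R)-lavandulyl triflate
Product: 6 (6S)-2-benzoyl-3,5-dihydroxy-6-[(2S)-5-methyl-2-(prop-1-en-2-yl)hex-4-en-1-yl]-4,6-di(prop-2-en-1-yl)cyclohexa-2,4-dien-1-one (one enol tautomer drawn)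
Conditions: LiHMDS (2.2 equiv), THF, −78 → 0 °C; then 5, 0 °C → rt; chromatographic separation of the C6 epimers
Reagents that add atoms: none
Why: Alkylative dearomatisation (SN2 C-alkylation of the lithium phloroglucinolate at an allyl-bearing ring carbon, the usual reactive site of 3,5-dialkyl acylphloroglucinols); C2′ comes unchanged from lavandulol, while the new quaternary C6 forms without control (about 1:1) and the 6S epimer, the only one whose ring closure places the C7 chain endo, is isolated.

Step 4
Reactants: 6 the (6S,2′S) dearomatised monocycle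
Product: 7 (1S,5S,7S)-1-benzoyl-4-hydroxy-8,8-dimethyl-7-(3-methylbut-2-en-1-yl)-3,5-di(prop-2-en-1-yl)bicyclo[3.3.1]non-3-ene-2,9-dione (type A core, C7 chain endo, i.e. on the side of the C2–C3–C4 bridge)
Conditions: hν (365 nm LED), degassed benzene, rt
Reagents that add atoms: none
Why: Excited-state intramolecular proton-transfer photocyclisation (a photochemical Markovnikov enol–ene hydroalkylation) in which the excited chelated benzoyl-enol protonates the isopropenyl CH2 and the tertiary C8 cation collapses in the ion pair onto the benzoyl-bearing C1 (kinetic type A closure, no acid to equilibrate, allyl groups not protonated); C1 is fixed by the bridge and the 6S,2′S relationship forces the C7 prenyl endo.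

Step 5
Reactants: 7 the 3,5-diallyl type A bicycle
Product: 8 (1S,5S,7S)-1-benzoyl-4-hydroxy-8,8-dimethyl-3,5,7-tris(3-methylbut-2-en-1-yl)bicyclo[3.3.1]non-3-ene-2,9-dione (7-epi-nemorosone-type, endo C7 prenyl)
Conditions: Hoveyda–Grubbs II (10 mol %), 2-methyl-2-butene/CH2Cl2, 40 °C, sealed tube
Reagents that add atoms: 2-methyl-2-butene, CC=C(C)C
Why: Olefin cross-metathesis of the two monosubstituted allyl groups with excess 2-methyl-2-butene installs both prenyl groups, while the existing trisubstituted prenyl, the enol and the ketones are spectators; no stereocentre is touched.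

Step 6
Reactants: 8 the tri-prenyl type A bicycle
Product: 9 target CNP0215795.1, (1R,3R,5S,7S,18S,28S): the 1-benzoyl-8,8-dimethyl-5-prenyl-bicyclo[3.3.1]nonane-2,4,9-trione in which C3 is bonded to C28 (C7–C27H2–C28H bridge), C29Me2–O–O–C18H closes a 1,2-dioxepane through C17H2 on C3, and C18 carries C19Me2–OOH
Conditions: Mn(OAc)3·2H2O (5–10 mol %), air (1 atm), AcOH, 5 mM, 15 °C, dark
Reagents that add atoms: dioxygen, O=O
Why: Proposed new method: Mn(III) oxidises the C2–C3–C4 enol to an electrophilic C3 radical (the normally nucleophilic enol carbon with reversed polarity), which adds 7-exo to C28 of the endo C7 prenyl held directly above it, the tertiary C29 radical captures O2, the C29 peroxyl radical adds 7-exo to C18 of the C3 prenyl, the tertiary C19 radical captures a second O2 and Mn(II)/H+ reduces the C19 peroxyl radical to the hydroperoxide, regenerating Mn(III); high dilution and low Mn loading favour the unimolecular peroxyl closure over premature reduction, C3 is fixed by the cage, C28 is expected to form with the CMe2 end over the less hindered C4/C5 flank (28S) and C18 through a chair-like peroxyl cyclisation (18S, H18 cis to H28), both under substrate control and not yet demonstrated; closest known reaction type is the Mn(III)-catalysed aerobic peroxidation of 1,3-dicarbonyls with alkenes to cyclic peroxides, combined with peroxyl-radical cyclisation/oxygenation.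

## Compound list

1 | 2,4,6-trihydroxybenzophenone | O=C(c1ccccc1)c1c(O)cc(O)cc1O | starting material
2 | allyl bromide (3-bromoprop-1-ene) | C=CCBr | starting material
3 | 3,5-diallyl-2,4,6-trihydroxybenzophenone | O=C(c1ccccc1)c1c(O)c(CC=C)c(O)c(CC=C)c1O | intermediate
4 | (R)-(−)-lavandulol, (2R)-5-methyl-2-(prop-1-en-2-yl)hex-4-en-1-ol | OC[C@@H](C(C)=C)CC=C(C)C | starting material
5 | (R)-lavandulyl triflate | O=S(=O)(OC[C@@H](C(C)=C)CC=C(C)C)C(F)(F)F | intermediate
6 | (6S)-2-benzoyl-3,5-dihydroxy-6-[(2S)-5-methyl-2-(prop-1-en-2-yl)hex-4-en-1-yl]-4,6-di(prop-2-en-1-yl)cyclohexa-2,4-dien-1-one | C=CC[C@@]1(C[C@H](CC=C(C)C)C(C)=C)C(=O)C(C(=O)c2ccccc2)=C(O)C(CC=C)=C1O | intermediate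
7 | (1S,5S,7S)-1-benzoyl-4-hydroxy-8,8-dimethyl-7-(3-methylbut-2-en-1-yl)-3,5-di(prop-2-en-1-yl)bicyclo[3.3.1]non-3-ene-2,9-dione | C=CC[C@]12C[C@H](CC=C(C)C)C(C)(C)[C@@](C(=O)c3ccccc3)(C2=O)C(=O)C(CC=C)=C1O | intermediate
8 | (1S,5S,7S)-1-benzoyl-4-hydroxy-8,8-dimethyl-3,5,7-tris(3-methylbut-2-en-1-yl)bicyclo[3.3.1]non-3-ene-2,9-dione | CC(C)=CC[C@]12C[C@H](CC=C(C)C)C(C)(C)[C@@](C(=O)c3ccccc3)(C2=O)C(=O)C(CC=C(C)C)=C1O | intermediate
9 | CNP0215795.1, (1R,3R,5S,7S,18S,28S) homoadamantane dioxepane hydroperoxide | CC(C)=CC[C@]12C[C@@H]3C[C@@H]4C(C)(C)OO[C@H](C(C)(C)OO)C[C@@]4(C1=O)C(=O)[C@](C(=O)c1ccccc1)(C2=O)C3(C)C | target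

## Step count and risks

Total steps: 6. Longest linear sequence: 5 (1 → 3 → 6 → 7 → 8 → 9, or 4 → 5 → 6 → 7 → 8 → 9).

The three steps most likely to fail are steps 6, 4 and 3.

**Step 6 (aerobic cascade).** Possible failures are direct O2 capture at C3, reduction of the C29 peroxyl radical before it cyclises (giving a peroxy-hemiketal on C4), or the wrong C28/C18 diastereomer. The fallback sets out from 8 and returns at 9 by splitting the cascade into separate events. Mn(OAc)3·2H2O (2.2 equiv) with Cu(OAc)2·H2O (1 equiv) in degassed AcOH at rt effects the same C3→C28 7-exo radical cyclisation without oxygen, and Cu(II) oxidises the C29 radical to the alkene, giving the C3–C28-cyclised homoadamantane-2,4,9-trione with an isopropenyl group on C28 F5. Mukaiyama–Isayama hydroperoxysilylation (Co(thd)2, O2, Et3SiH, DCE), in which the 1,1-disubstituted alkene reacts ahead of the two prenyl groups, gives the C29 triethylsilyl peroxide F6. HF·pyridine releases the C29 hydroperoxide F7. A classical peroxyl-radical chain (di-tert-butyl peroxyoxalate initiator, O2, benzene, rt) then closes the dioxepane by 7-exo attack on the C3 prenyl and captures O2 to give 9.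

**Step 4 (type A photocyclisation).** Possible failures are closure at C3 or oxygen, or proton transfer to the side-chain prenyl. The fallback sets out from 1 and 5 and returns at 8, dropping both the allyl placeholders and the photochemistry. Diprenylation of 1 (prenyl bromide, aq. KOH) gives 2,4,6-trihydroxy-3,5-bis(3-methylbut-2-en-1-yl)benzophenone (clusiaphenone B) F3. Alkylation with 5 as in step 3 and separation of epimers gives the (6S,2′S) diprenyl monocycle F4. Ring B is then closed in the ground state by metal-hydride hydrogen-atom transfer with radical–polar crossover (Co(salen) cat., N-fluoro-2,4,6-collidinium triflate, PhSiH3, acetone, 0 °C). Hydrogen-atom transfer should select the 1,1-disubstituted isopropenyl group over the trisubstituted prenyl alkenes, and the tertiary C8 cation equivalent is captured irreversibly by the triketonate; capture at C1 rather than C3 or oxygen is the open question. If C1 capture holds, this gives 8 directly and makes step 5 unnecessary.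

**Step 3 (alkylative dearomatisation).** Possible failures are O-alkylation or a sluggish reaction of the β-branched triflate at a substituted ring carbon. The fallback sets out from 1 and 5 and returns at 6 by reversing the order of the two C-alkylations. Treating 1 with LiHMDS and 5 lets the unactivated electrophile meet an unsubstituted ring carbon, giving {2,4,6-trihydroxy-3-[(2S)-5-methyl-2-(prop-1-en-2-yl)hex-4-en-1-yl]phenyl}(phenyl)methanone F1. One equivalent of 2 in aq. KOH fills the remaining free ring position, giving the 3-allyl-5-lavandulyl-2,4,6-trihydroxybenzophenone F2. A second allylation with the reactive allylic bromide 2 then dearomatises at the lavandulyl-bearing carbon to give 6, which is separated from its C6 epimer and the gem-diallyl regioisomer.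

Further compounds
F1 | step 3 | {2,4,6-trihydroxy-3-[(2S)-5-methyl-2-(prop-1-en-2-yl)hex-4-en-1-yl]phenyl}(phenyl)methanone | O=C(c1ccccc1)c1c(O)cc(O)c(C[C@H](CC=C(C)C)C(C)=C)c1O
F2 | step 3 | {3-allyl-2,4,6-trihydroxy-5-[(2S)-5-methyl-2-(prop-1-en-2-yl)hex-4-en-1-yl]phenyl}(phenyl)methanone | O=C(c1ccccc1)c1c(O)c(CC=C)c(O)c(C[C@H](CC=C(C)C)C(C)=C)c1O
F3 | step 4 | 2,4,6-trihydroxy-3,5-bis(3-methylbut-2-en-1-yl)benzophenone (clusiaphenone B) | O=C(c1ccccc1)c1c(O)c(CC=C(C)C)c(O)c(CC=C(C)C)c1O
F4 | step 4 | (6S)-2-benzoyl-3,5-dihydroxy-6-[(2S)-5-methyl-2-(prop-1-en-2-yl)hex-4-en-1-yl]-4,6-bis(3-methylbut-2-en-1-yl)cyclohexa-2,4-dien-1-one | CC(C)=CC[C@@]1(C[C@H](CC=C(C)C)C(C)=C)C(=O)C(C(=O)c2ccccc2)=C(O)C(CC=C(C)C)=C1O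
F5 | step 6 | (1R,3R,5S,7S,28R) C3–C28-cyclised 1-benzoyl-8,8-dimethyl-3,5-diprenyl-homoadamantane-2,4,9-trione with isopropenyl on C28 | CC(C)=CC[C@]12C[C@@H]3C[C@H](C(C)=C)[C@](CC=C(C)C)(C1=O)C(=O)[C@](C(=O)c1ccccc1)(C2=O)C3(C)C
F6 | step 6 | (1R,3R,5S,7S,28S) C29 triethylsilyl peroxide of the same homoadamantane trione | CC(C)=CC[C@]12C[C@@H]3C[C@H](C(C)(C)OO[Si](CC)(CC)CC)[C@](CC=C(C)C)(C1=O)C(=O)[C@](C(=O)c1ccccc1)(C2=O)C3(C)C
F7 | step 6 | (1R,3R,5S,7S,28S) C29 hydroperoxide of the same homoadamantane trione | CC(C)=CC[C@]12C[C@@H]3C[C@H](C(C)(C)OO)[C@](CC=C(C)C)(C1=O)C(=O)[C@](C(=O)c1ccccc1)(C2=O)C3(C)C
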